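26 ⇐ 25 (desilylation) ⇐ Evans–Tishchenko union of epoxy β-hydroxy ketone 21 and O-silylvanillin 23, which in one step sets C8, puts the aryl ester on O6 and leaves O8 free.
21 ⇐ hydroxyl-directed epoxidation of C4=C5 in dienone 20 ⇐ reductive desulfonylation of β-keto sulfone 19.
19 ⇐ C8–C9 bond: the C9 allyl sulfone carbanion of cis-β-lactone 15 attacks the lactone carbonyl C8 and the acyl group moves from O6 to C9, so the four-membered ring is traded for the ten-membered carbocycle.
Enabling feature: O6 and C8 stand 1,3 across C7 and can be tied into an oxetan-2-one ring (O–C6–C7–C8) that stores C6/C7 and activates C8. C9 is the allylic CH2 beside C10=C1, and the E olefins C1=C10 and C4=C5 in the tether C5–C4–C3–C2–C1–C10–C9 exclude every smaller ring.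
15 ⇐ Evans syn aldol of isovaleryl imide 9 and 8-sulfonylgeranial 6 (five steps from geranyl acetate 1). Ring order: oxetanone, cyclodecadiene, oxirane.

Key step: step 10

Remark on numbering: carbons are numbered as in germacranes. C6 carries the ester oxygen, C7 the isopropyl group and C8 the free hydroxyl. C9 is the neighbouring ring CH2, C10(CH3)=C1 is the olefin, C2 and C3 are the two CH2 groups, and C4(CH3)–C5 is the epoxide. The open-chain precursors keep these numbers.
Remark on the chemistry: 19 is assumed to form as a mixture of C9 epimers and is carried on as such, because step 11 erases this centre. The hemiketal and hemiacetal centres of 17 and 24 are likewise left undefined.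

Step 1
Reactants: 1 geranyl acetate
Product: 2 (2E,6E)-8-hydroxy-3,7-dimethylocta-2,6-dien-1-yl acetate
Conditions: SeO2 (10 mol %), t-BuOOH, salicylic acid (10 mol %), CH2Cl2, rt
Reagents that add atoms: tert-butyl hydroperoxide CC(C)(C)OO
Why: SeO2/t-BuOOH allylic oxidation (ene reaction, then [2,3]-sigmatropic shift) attacks the electron-richer terminal olefin at its E methyl group only, which fixes the E geometry of the later C1=C10 olefin.

Step 2
Reactants: 2 (2E,6E)-8-hydroxy-3,7-dimethylocta-2,6-dien-1-yl acetate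
Product: 3 (2E,6E)-8-bromo-3,7-dimethylocta-2,6-dien-1-yl acetate
Conditions: CBr4, PPh3, CH2Cl2, 0 °C
Reagents that add atoms: carbon tetrabromide BrC(Br)(Br)Br
Why: The Appel reaction replaces the primary allylic hydroxyl by SN2 displacement, without allylic shift or loss of olefin geometry.

Step 3
Reactants: 3 (2E,6E)-8-bromo-3,7-dimethylocta-2,6-dien-1-yl acetate
Product: 4 (2E,6E)-3,7-dimethyl-8-(phenylsulfonyl)octa-2,6-dien-1-yl acetate
Conditions: PhSO2Na, DMF, rt
Reagents that add atoms: sodium benzenesulfinate [Na+].[O-]S(=O)c1ccccc1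
Why: SN2 S-alkylation of the sulfinate by the primary allylic bromide installs the sulfone that later acidifies C9.

Step 4
Reactants: 4 (2E,6E)-3,7-dimethyl-8-(phenylsulfonyl)octa-2,6-dien-1-yl acetate
Product: 5 (2E,6E)-3,7-dimethyl-8-(phenylsulfonyl)octa-2,6-dien-1-ol
Conditions: K2CO3 (0.2 equiv), MeOH, 0 °C to rt
Reagents that add atoms: none
Why: Base-catalysed transesterification frees the primary allylic alcohol and is too mild to deprotonate or isomerise the allyl sulfone.

Step 5
Reactants: 5 (2E,6E)-3,7-dimethyl-8-(phenylsulfonyl)octa-2,6-dien-1-ol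
Product: 6 (2E,6E)-3,7-dimethyl-8-(phenylsulfonyl)octa-2,6-dienal
Conditions: TEMPO (10 mol %), PhI(OAc)2, MeCN/pH 7 buffer, 0 °C
Reagents that add atoms: none
Why: Oxoammonium oxidation (TEMPO/PhI(OAc)2) stops at the enal and is a standard way to oxidise geraniol-type alcohols without E/Z leakage.

Step 6
Reactants: 7 (S)-4-benzyl-1,3-oxazolidin-2-one; 8 3-methylbutanoyl chloride
Product: 9 (S)-4-benzyl-3-(3-methylbutanoyl)-1,3-oxazolidin-2-one
Conditions: Et3N, DMAP (10 mol %), CH2Cl2, 0 °C to rt
Reagents that add atoms: none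
Why: DMAP-catalysed N-acylation of the oxazolidinone by the acid chloride is the standard loading of the Evans auxiliary.

Step 7
Reactants: 9 (S)-4-benzyl-3-(3-methylbutanoyl)-1,3-oxazolidin-2-one; 6 (2E,6E)-3,7-dimethyl-8-(phenylsulfonyl)octa-2,6-dienal
Product: 12 (4S)-4-benzyl-3-[(2S,3R,4E,8E)-3-hydroxy-5,9-dimethyl-10-(phenylsulfonyl)-2-(propan-2-yl)deca-4,8-dienoyl]-1,3-oxazolidin-2-one, via Z boron enolate 10 (not isolated), via boron aldolate 11 (not isolated)
Conditions: Bu2BOTf, Et3N, CH2Cl2, −78 to 0 °C; 6, −78 to 0 °C; then pH 7 buffer, MeOH, 30% H2O2, 0 °C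
Reagents that add atoms: none
Why: In the Evans syn aldol reaction the Z enolate 10 reacts through a Zimmerman–Traxler chair on the face away from the benzyl group, so C6 and C7 are set syn and in the absolute sense dictated by the S auxiliary, and enals are among the best partners for this reaction.

Step 8
Reactants: 12 syn aldol adduct
Product: 14 (2S,3R,4E,8E)-3-hydroxy-5,9-dimethyl-10-(phenylsulfonyl)-2-(propan-2-yl)deca-4,8-dienoic acid, via lithium percarboxylate 13 (not isolated)
Conditions: LiOH, 30% H2O2, THF/H2O, 0 °C; Na2SO3; then 1 M HCl to pH 3, 0 °C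
Reagents that add atoms: hydrogen peroxide OO
Why: Hydroperoxide cleavage attacks the exocyclic imide carbonyl selectively even beside the isopropyl branch, so the auxiliary is released without epimerisation at C7.

Step 9
Reactants: 14 β-hydroxy acid
Product: 15 cis-β-lactone (3S,4R)-4-[(1E,5E)-2,6-dimethyl-7-(phenylsulfonyl)hepta-1,5-dien-1-yl]-3-(propan-2-yl)oxetan-2-one
Conditions: PhSO2Cl (2 equiv), pyridine, 0 to 4 °C
Reagents that add atoms: none
Why: β-Lactonisation by carboxyl activation lets the C6 hydroxyl close the ring in the 4-exo-trig mode with retention at C6 and C7, so the syn acid gives the cis lactone, and the cold basic medium keeps the allylic C6–O bond from ionising.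

Step 10
Reactants: 15 cis-β-lactone
Product: 19 (3E,7E,9R,10S)-9-hydroxy-3,7-dimethyl-2-(phenylsulfonyl)-10-(propan-2-yl)cyclodeca-3,7-dien-1-one, via lithiated sulfone 16 (not isolated), via bicyclic hemiketal alkoxide 17 (not isolated), via lithium enolate 18 (not isolated)
Conditions: LiN(SiMe3)2 (1.05 equiv, added over 2 h), THF (1 mM), −78 to −20 °C; AcOH, −78 °C
Reagents that add atoms: none
Why: Proposed new method: LiN(SiMe3)2 removes the C9–H beside the sulfone (more acidic than the shielded C7–H of the lactone) to give 16, whose α-carbon adds to the strained lactone carbonyl C8 to give 17, and collapse of 17 with cleavage of the C8–O bond moves the acyl group from O6 to C9 and turns the four-membered ring into the ten-membered carbocycle. The closest known reaction types are the acyl–oxygen opening of β-lactones by lithiated sulfones and phosphonates, the ring-enlarging intramolecular acyl substitution of lactones by tethered carbanions, and the closure of (E,E)-cyclodecadienes by sulfur- or cyano-stabilised carbanions, and only their combination for a medium ring is new. The ring closes in the 10-exo-trig mode, driven by release of the oxetanone strain and by the proton shift from C9 to the C6 alkoxide that leaves the stabilised enolate 18 as a sink, so one equivalent of base suffices and neither retro-aldol cleavage nor epimerisation at C7 can follow. No lasting stereocenter is made: C8 in 17 and C9 in 19 are transient, C6 and C7 come unchanged from the cis lactone, and both olefins keep the E geometry because the sulfonyl carbanion stays localised on its α-carbon. The step needs acyl–oxygen rather than alkyl–oxygen cleavage, α- rather than γ-attack and ring closure rather than oligomerisation; attack of C9 at C6 or C4, or of C1 at C8, would force an E olefin into an eight- or six-membered ring, so the two E olefins of the tether leave C8 as the only reachable electrophile, and the 1 mM dilution suppresses intermolecular acylation.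

Step 11
Reactants: 19 β-keto sulfone
Product: 20 (3E,7E,9R,10S)-9-hydroxy-3,7-dimethyl-10-(propan-2-yl)cyclodeca-3,7-dien-1-one
Conditions: SmI2 (2.2 equiv), THF/MeOH, −78 °C
Reagents that add atoms: none
Why: Reductive desulfonylation of a β-keto sulfone by SmI2 cleaves the C9–S bond within minutes, and kinetic protonation at C9 keeps the C1=C10 olefin E and out of conjugation while C7 and the hydroxy ketone are untouched at −78 °C.

Step 12
Reactants: 20 hydroxy dienone
Product: 21 (1R,2S,3S,6E,10R)-2-hydroxy-6,10-dimethyl-3-(propan-2-yl)-11-oxabicyclo[8.1.0]undec-6-en-4-one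
Conditions: VO(acac)2 (5 mol %), t-BuOOH (decane), CH2Cl2, 0 °C
Reagents that add atoms: tert-butyl hydroperoxide CC(C)(C)OO
Why: Hydroxyl-directed epoxidation touches only the allylic C4=C5 olefin, and with C6–H eclipsing the olefin to avoid A(1,3) strain against the C4 methyl group the oxygen is delivered to the outer ring face on which O6 sits, which should give the trans (4R,5R) epoxide syn (threo) to O6.

Step 13
Reactants: 22 vanillin
Product: 23 4-[(tert-butyldimethylsilyl)oxy]-3-methoxybenzaldehyde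
Conditions: TBSCl, imidazole, DMF, rt
Reagents that add atoms: tert-butyldimethylsilyl chloride CC(C)(C)[Si](C)(C)Cl
Why: Imidazole-promoted silylation masks the phenol, which would otherwise quench the samarium catalyst of the next step.

Step 14
Reactants: 21 epoxy β-hydroxy ketone; 23 4-[(tert-butyldimethylsilyl)oxy]-3-methoxybenzaldehyde
Product: 25 (1R,2S,3R,4R,6E,10R)-4-hydroxy-6,10-dimethyl-3-(propan-2-yl)-11-oxabicyclo[8.1.0]undec-6-en-2-yl 4-[(tert-butyldimethylsilyl)oxy]-3-methoxybenzoate, via hemiacetal 24 (not isolated)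
Conditions: SmI2 (30 mol %), 23 (5 equiv), THF, −10 °C, dark
Reagents that add atoms: none
Why: In the Evans–Tishchenko reaction O6 adds to the aldehyde to give 24, and within a chair-like array bridged by trivalent samarium its formyl hydrogen is delivered intramolecularly to the C8 ketone, which sets the 8R carbinol 1,3-anti to O6 and leaves the aryl ester on O6 only.

Step 15
Reactants: 25 silyl-protected ester
Product: 26 (1R,2S,3R,4R,6E,10R)-4-hydroxy-6,10-dimethyl-3-(propan-2-yl)-11-oxabicyclo[8.1.0]undec-6-en-2-yl 4-hydroxy-3-methoxybenzoate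
Conditions: Bu4NF, AcOH, THF, 0 °C
Reagents that add atoms: none
Why: Buffered fluoride cleaves the aryl silyl ether rapidly and leaves the ester, the epoxide, the olefin and the secondary alcohol untouched.

Compound list
1 | geranyl acetate | CC(C)=CCC/C(C)=C/COC(C)=O | starting material
2 | (2E,6E)-8-hydroxy-3,7-dimethylocta-2,6-dien-1-yl acetate | OC/C(C)=C/CC/C(C)=C/COC(C)=O | intermediate
3 | (2E,6E)-8-bromo-3,7-dimethylocta-2,6-dien-1-yl acetate | BrC/C(C)=C/CC/C(C)=C/COC(C)=O | intermediate
4 | (2E,6E)-3,7-dimethyl-8-(phenylsulfonyl)octa-2,6-dien-1-yl acetate | O=S(=O)(c1ccccc1)C/C(C)=C/CC/C(C)=C/COC(C)=O | intermediate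
5 | (2E,6E)-3,7-dimethyl-8-(phenylsulfonyl)octa-2,6-dien-1-ol | O=S(=O)(c1ccccc1)C/C(C)=C/CC/C(C)=C/CO | intermediate
6 | (2E,6E)-3,7-dimethyl-8-(phenylsulfonyl)octa-2,6-dienal | O=S(=O)(c1ccccc1)C/C(C)=C/CC/C(C)=C/C=O | intermediate
7 | (S)-4-benzyl-1,3-oxazolidin-2-one | O=C1N[C@@H](Cc2ccccc2)CO1 | starting material
8 | 3-methylbutanoyl chloride | CC(C)CC(Cl)=O | starting material
9 | (S)-4-benzyl-3-(3-methylbutanoyl)-1,3-oxazolidin-2-one | CC(C)CC(=O)N1[C@@H](Cc2ccccc2)COC1=O | intermediate
10 | Z dibutylboron enolate of 9 | CC(C)/C=C(\OB(CCCC)CCCC)N1[C@@H](Cc2ccccc2)COC1=O | intermediate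
11 | dibutylboron aldolate of 12 | CC(C)[C@H](C(=O)N1[C@@H](Cc2ccccc2)COC1=O)[C@H](OB(CCCC)CCCC)/C=C(\C)CC/C=C(\C)CS(=O)(=O)c1ccccc1 | intermediate
12 | (4S)-4-benzyl-3-[(2S,3R,4E,8E)-3-hydroxy-5,9-dimethyl-10-(phenylsulfonyl)-2-(propan-2-yl)deca-4,8-dienoyl]-1,3-oxazolidin-2-one | CC(C)[C@H](C(=O)N1[C@@H](Cc2ccccc2)COC1=O)[C@H](O)/C=C(\C)CC/C=C(\C)CS(=O)(=O)c1ccccc1 | intermediate
13 | lithium percarboxylate of 14 | CC(C)[C@H](C(=O)OO[Li])[C@H](O)/C=C(\C)CC/C=C(\C)CS(=O)(=O)c1ccccc1 | intermediate
14 | (2S,3R,4E,8E)-3-hydroxy-5,9-dimethyl-10-(phenylsulfonyl)-2-(propan-2-yl)deca-4,8-dienoic acid | CC(C)[C@H](C(=O)O)[C@H](O)/C=C(\C)CC/C=C(\C)CS(=O)(=O)c1ccccc1 | intermediate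
15 | (3S,4R)-4-[(1E,5E)-2,6-dimethyl-7-(phenylsulfonyl)hepta-1,5-dien-1-yl]-3-(propan-2-yl)oxetan-2-one (cis) | CC(C)[C@@H]1C(=O)O[C@@H]1/C=C(\C)CC/C=C(\C)CS(=O)(=O)c1ccccc1 | intermediate
16 | C9-lithiated sulfone of 15 | CC(C)[C@@H]1C(=O)O[C@@H]1/C=C(\C)CC/C=C(\C)C([Li])S(=O)(=O)c1ccccc1 | intermediate
17 | bicyclic hemiketal lithium alkoxide (oxetane bridging C6 and C8 of the ten-membered ring) | CC(C)[C@@H]1C2(O[Li])O[C@@H]1/C=C(\C)CC/C=C(\C)C2S(=O)(=O)c1ccccc1 | intermediate
18 | lithium C8=C9 enolate of 19 | CC(C)[C@@H]1C(O[Li])=C(S(=O)(=O)c2ccccc2)/C(C)=C/CC/C(C)=C/[C@H]1O | intermediate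
19 | (3E,7E,9R,10S)-9-hydroxy-3,7-dimethyl-2-(phenylsulfonyl)-10-(propan-2-yl)cyclodeca-3,7-dien-1-one (both epimers at the sulfonyl carbon) | CC(C)[C@@H]1C(=O)C(S(=O)(=O)c2ccccc2)/C(C)=C/CC/C(C)=C/[C@H]1O | intermediate
20 | (3E,7E,9R,10S)-9-hydroxy-3,7-dimethyl-10-(propan-2-yl)cyclodeca-3,7-dien-1-one | CC(C)[C@@H]1C(=O)C/C(C)=C/CC/C(C)=C/[C@H]1O | intermediate
21 | (1R,2S,3S,6E,10R)-2-hydroxy-6,10-dimethyl-3-(propan-2-yl)-11-oxabicyclo[8.1.0]undec-6-en-4-one | CC(C)[C@@H]1C(=O)C/C(C)=C/CC[C@@]2(C)O[C@@H]2[C@H]1O | intermediate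
22 | vanillin | COc1cc(C=O)ccc1O | starting material
23 | 4-[(tert-butyldimethylsilyl)oxy]-3-methoxybenzaldehyde | COc1cc(C=O)ccc1O[Si](C)(C)C(C)(C)C | intermediate
24 | hemiacetal of 21 (through O6) and 23 | CC(C)[C@@H]1C(=O)C/C(C)=C/CC[C@@]2(C)O[C@@H]2[C@H]1OC(O)c1ccc(O[Si](C)(C)C(C)(C)C)c(OC)c1 | intermediate
25 | (1R,2S,3R,4R,6E,10R)-4-hydroxy-6,10-dimethyl-3-(propan-2-yl)-11-oxabicyclo[8.1.0]undec-6-en-2-yl 4-[(tert-butyldimethylsilyl)oxy]-3-methoxybenzoate | COc1cc(C(=O)O[C@H]2[C@H](C(C)C)[C@H](O)C/C(C)=C/CC[C@@]3(C)O[C@H]23)ccc1O[Si](C)(C)C(C)(C)C | intermediate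
26 | (1R,2S,3R,4R,6E,10R)-4-hydroxy-6,10-dimethyl-3-(propan-2-yl)-11-oxabicyclo[8.1.0]undec-6-en-2-yl 4-hydroxy-3-methoxybenzoate | COc1cc(C(=O)O[C@H]2[C@H](C(C)C)[C@H](O)C/C(C)=C/CC[C@@]3(C)O[C@H]23)ccc1O | target

Total step count: 15. Longest linear sequence: 13 (steps 1–5, 7–12, 14 and 15).

Steps most likely to fail

Step 10. Intermolecular acylation (oligomerisation), proton transfer from C7–H to the carbanion, or ionisation of the allylic C6–O bond of the lactone could outrun the ten-membered closure. The fallback sets out from 12 and comes back at 19. It replaces the strained lactone by an open-chain acyl donor and uses the classical condensation of a lithiated sulfone with a carboxylic acid derivative.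
- The hydroxyl of 12 is silylated (Et3SiOTf, 2,6-lutidine) to the triethylsilyl ether F1.
- The auxiliary is displaced by LiSEt to give the S-ethyl thioester F2.
- F2 is cyclised with LiN(SiMe3)2 (2.1 equiv) under high dilution to the silyl-protected β-keto sulfone F3.
- HF·pyridine then frees O6 and gives 19.

Step 14. Hemiacetal formation and hydride transfer may be slow with the electron-rich aldehyde, so that retro-aldol opening of the ring or acyl migration from O6 to O8 gains ground. The fallback sets out from 21 and comes back at 26. It separates the reduction from the introduction of the vanillate.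
- 21 is submitted to the samarium-catalysed reaction with 4-nitrobenzaldehyde, a far more electrophilic partner, to give the 6-O-(4-nitrobenzoate) F4.
- O8 is capped (Et3SiOTf, 2,6-lutidine) to give the silyl ether F5.
- The activated ester is removed with K2CO3 in MeOH to give the 6-alcohol F6.
- 4-[(tert-Butyldimethylsilyl)oxy]-3-methoxybenzoic acid F7, made from 23 by Pinnick oxidation, is attached by Steglich esterification to give the bis-silyl ester F8.
- Bu4NF/AcOH removes both silyl groups to give 26.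

Step 12. Poor facial selectivity in the flexible ring, attack on the C1=C10 olefin, or transannular opening of the new epoxide by that olefin on the Lewis acidic vanadium centre could erode the result. The fallback sets out from 12 and comes back at 21. It moves the epoxidation to the open chain, where A(1,3)-controlled, hydroxyl-directed epoxidation of such trisubstituted allylic alcohols has direct acyclic analogy.
- VO(acac)2/t-BuOOH converts 12 into the epoxy aldol adduct F9.
- LiOH/H2O2 with a buffered work-up gives the epoxy acid F10.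
- PhSO2Cl in pyridine gives the epoxy β-lactone F11.
- The conditions of step 10 give the epoxy β-keto sulfone F12.
- SmI2 in THF/MeOH gives 21.

Further compounds
F1 | step 10 | triethylsilyl ether of 12 | CC(C)[C@H](C(=O)N1[C@@H](Cc2ccccc2)COC1=O)[C@H](O[Si](CC)(CC)CC)/C=C(\C)CC/C=C(\C)CS(=O)(=O)c1ccccc1
F2 | step 10 | S-ethyl (2S,3R,4E,8E)-5,9-dimethyl-10-(phenylsulfonyl)-2-(propan-2-yl)-3-[(triethylsilyl)oxy]deca-4,8-dienethioate | CC(C)[C@H](C(=O)SCC)[C@H](O[Si](CC)(CC)CC)/C=C(\C)CC/C=C(\C)CS(=O)(=O)c1ccccc1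
F3 | step 10 | triethylsilyl ether of 19 | CC(C)[C@@H]1C(=O)C(S(=O)(=O)c2ccccc2)/C(C)=C/CC/C(C)=C/[C@H]1O[Si](CC)(CC)CC
F4 | step 14 | (1R,2S,3R,4R,6E,10R)-4-hydroxy-6,10-dimethyl-3-(propan-2-yl)-11-oxabicyclo[8.1.0]undec-6-en-2-yl 4-nitrobenzoate | O=C(O[C@H]1[C@H](C(C)C)[C@H](O)C/C(C)=C/CC[C@@]2(C)O[C@H]12)c1ccc([N+](=O)[O-])cc1
F5 | step 14 | 8-O-triethylsilyl ether of F4 | O=C(O[C@H]1[C@H](C(C)C)[C@H](O[Si](CC)(CC)CC)C/C(C)=C/CC[C@@]2(C)O[C@H]12)c1ccc([N+](=O)[O-])cc1
F6 | step 14 | 8-O-triethylsilyl epoxy diol with free 6-hydroxyl | O[C@H]1[C@H](C(C)C)[C@H](O[Si](CC)(CC)CC)C/C(C)=C/CC[C@@]2(C)O[C@H]12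
F7 | step 14 | 4-[(tert-butyldimethylsilyl)oxy]-3-methoxybenzoic acid | COc1cc(C(=O)O)ccc1O[Si](C)(C)C(C)(C)C
F8 | step 14 | 8-O-triethylsilyl ether of 25 | COc1cc(C(=O)O[C@H]2[C@H](C(C)C)[C@H](O[Si](CC)(CC)CC)C/C(C)=C/CC[C@@]3(C)O[C@H]23)ccc1O[Si](C)(C)C(C)(C)C
F9 | step 12 | (4R,5R)-epoxide of aldol adduct 12 | CC(C)[C@H](C(=O)N1[C@@H](Cc2ccccc2)COC1=O)[C@H](O)[C@H]1O[C@]1(C)CC/C=C(\C)CS(=O)(=O)c1ccccc1
F10 | step 12 | (4R,5R)-epoxide of acid 14 | CC(C)[C@H](C(=O)O)[C@H](O)[C@H]1O[C@]1(C)CC/C=C(\C)CS(=O)(=O)c1ccccc1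
F11 | step 12 | (4R,5R)-epoxide of β-lactone 15 | CC(C)[C@@H]1C(=O)O[C@@H]1[C@H]1O[C@]1(C)CC/C=C(\C)CS(=O)(=O)c1ccccc1
F12 | step 12 | 9-(phenylsulfonyl) derivative of 21 | CC(C)[C@@H]1C(=O)C(S(=O)(=O)c2ccccc2)/C(C)=C/CC[C@@]2(C)O[C@@H]2[C@H]1O
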